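- Which of these flasks do I charge again, if what I want at the reading is target and not over-reaction product?

| flask | starting material | coupling partner | capture agent | temperature | time | remark |
|---|---|---|---|---|---|---|
| gamma | 1.0 mM | 1.00 mM (fed, over 4.0 min) | 0.100 mM | 70 °C | 6.0 min | all else is in the flask from the start; the feed brings no volume worth counting |
| theta | 1.0 mM | 1.00 mM | 0.100 mM | 70 °C | 6.0 min | everything together at the start |
| epsilon | 1.0 mM | 1.00 mM (fed, over 4.0 min) | 0.100 mM |  | 6.0 min | the addition at 50 °C, then warmed to 70 °C; the feed brings no volume worth counting |
| zeta | 1.0 mM (fed, over 4.0 min) | 1.00 mM | 0.100 mM | 70 °C | 6.0 min | all else is in the flask from the start; the feed brings no volume worth counting |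

    starting material + coupling partner → open intermediate (k1 = 1040 /M/s, Ea1 = 38.0 kJ/mol)
    open intermediate → target (k2 = 0.0215 /s, Ea2 = 83.0 kJ/mol)
    target → over-reaction product (k3 = 0.00121 /s, Ea3 = 100 kJ/mol)
    open intermediate + capture agent → trapped intermediate (k4 = 2.74 /M/s, Ea4 = 56.0 kJ/mol)
    (constants at 70 °C)

- at 70 °C the constants are as listed, elsewhere as the activation energies make them

- which flask leads in share of target in target plus over-reaction product ("all alike" within 1.5 percentage points) (gamma / theta / epsilon / zeta / all alike)
- share of target in target plus over-reaction product at the end, gamma
- share of target in target plus over-reaction product at the end, theta
- share of target in target plus over-reaction product at the end, epsilon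
- share of target in target plus over-reaction product at the end, zeta

- With the charges of theta as they stand at the start, the coupling step has a half-life of 0.67 s, far shorter than the 0.54 min of the step to target. So I take the step to target as the rate-limiting step of theta, and target as appearing on average 46.5 s after the start.
- In theta, capture has a half-life of 42 min, far longer than that of the step to target, so I set trapping aside.
- I carry one number, 0.379 for theta: the exposure, meaning the over-reaction rate constant times the time from the average birth of target to the reading. I take the share as the exponential of minus the exposure, which gives 68.5 % for theta.
- The dosing time is far longer than the lifetime of starting material against everything charged, by a factor of 250. So I take the feed as moving the average birth later by 2.00 min.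
- This lowers the exposure of gamma to 0.234, and the share to 79.1 %. Zeta is the same, because the coupling step treats its two equal charges alike.
- In epsilon, over-reaction has the highest activation energy of the scheme, so I count the cold exposure as nothing. I count for target the 2.00 min after warming, which gives 0.145, less than in gamma.
- That puts epsilon near 86.5 %, or somewhat better if some target forms after warming. This is a lead of 7.4 percentage points over gamma and zeta, so I commit to charging epsilon.
- The forecast also names epsilon, on the ground of “how long target sits exposed”. It gives 79.5 % for gamma and 79.5 % for zeta, with 69 % for theta and 88.8 % for epsilon. The last two stand above mine.
- The simulation puts epsilon in the lead at 88.9 %, with gamma at 79.3 %, zeta at 79.3 % and theta at 68.9 %. So I charge epsilon again. At 6.00 min epsilon holds target at 82.2 % of the starting material charged, and open intermediate at 5.44 %.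
- Theta left until 25 min, with amounts and temperature held, takes the same reckoning. The added time raises the exposure from 0.379 to 1.76, which gives a share of 17.2 %. That flask reads a share of 17.4 %, with target at 17.2 % of the starting material charged.

(The rate constants are assumed.)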